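**Retrosynthetic overview**

1. Feature: with the veratryl half numbered C7 (ArCH2), C8 (CH), C9 (CH2OAc) and the syringyl half primed, the chain C7–C8–C8'–C7' with C9 and C9' on the adjacent (8R,8'R) carbons is a 2,5-diarylthiolane-3,4-dicarbonyl compound minus the ring sulfur that bridges C7 and C7'.
2. Endgame: target ⇐ selective aryl-acetate cleavage of the triacetate ⇐ triol 19 ⇐ LiAlH4 on bis-imide 18 ⇐ Raney Ni cleavage of C7–S and C7'–S (and of the benzyl ether) in thiolane 16.
3. Key disconnection: the thiolane (the only ring built, later opened) ⇒ 1,3-diaryl thiocarbonyl ylide 15 (C7–S–C7') plus the C8=C8' bond of N,N'-fumaroylbis[(2R)-bornane-10,2-sultam] 14; C7–C8 and C7'–C8' form together.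
4. The ylide comes from bis(α-silylbenzyl) sulfoxide 11. Each benzylic carbon receives its silyl group (PhMe2Si, from the silyllithium and the aldehyde) before the C–S bonds are made, so no deprotonation of a mixed dibenzyl sulfide, with its risk of geminal disilylation, is needed.
5. The fumaric unit carries bornane sultams because the ylide excludes Lewis acids and N-enoyl sultams keep a strong π-facial bias in uncatalysed cycloadditions; they also make the desulfurised product a diastereomer that can be purified.

Key step: step 10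

Assumption: the uncatalysed cycloaddition is taken to follow the accepted topicity of N-enoyl (2R)-bornane-10,2-sultams (attack on the Cα-re face of the s-cis, C=O/SO2-anti conformer); should the major adduct prove to belong to the (3S,4S) series, the equally available (2S)-sultam would be used with no other change.

**Route**

Step 1
Reactants: 1 3,4-dimethoxybenzaldehyde
Product: 2 (3,4-dimethoxyphenyl)[dimethyl(phenyl)silyl]methanol (racemic)
Conditions: PhMe2SiLi (from PhMe2SiCl, Li, THF, 0 °C), THF, −78 °C; AcOH, −78 °C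
Reagents that add atoms: dimethylphenylsilyllithium, [Li][Si](C)(C)c1ccccc1
Why: 1,2-addition of a silyllithium to an aryl aldehyde, in which the lithium alkoxide of the α-silyl alcohol is stable at −78 °C and is protonated before warming so that Brook rearrangement should not intervene; the new centre is racemic and is erased later.

Step 2
Reactants: 2 (3,4-dimethoxyphenyl)[dimethyl(phenyl)silyl]methanol
Product: 3 [chloro(3,4-dimethoxyphenyl)methyl]dimethyl(phenyl)silane (racemic)
Conditions: SOCl2, pyridine, CH2Cl2, 0 °C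
Reagents that add atoms: thionyl chloride, O=S(Cl)Cl
Why: chlorodehydroxylation of a benzylic alcohol via its chlorosulfite, assisted by the electron-rich arene, under buffered conditions that the C–Si bond tolerates.

Step 3
Reactants: 3 [chloro(3,4-dimethoxyphenyl)methyl]dimethyl(phenyl)silane
Product: 4 S-{(3,4-dimethoxyphenyl)[dimethyl(phenyl)silyl]methyl} thioacetate (racemic)
Conditions: KSAc, DMF, 0 °C → rt
Reagents that add atoms: potassium thioacetate, CC(=O)[S-].[K+]
Why: nucleophilic substitution of an activated benzylic chloride by thioacetate, a soft sulfur nucleophile that does not attack silicon.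

Step 4
Reactants: 5 syringaldehyde (4-hydroxy-3,5-dimethoxybenzaldehyde)
Product: 6 4-(benzyloxy)-3,5-dimethoxybenzaldehyde
Conditions: BnBr, K2CO3, DMF, 60 °C
Reagents that add atoms: benzyl bromide, BrCc1ccccc1
Why: Williamson ether synthesis on the phenoxide, masking the acidic phenol before the silyllithium step.

Step 5
Reactants: 6 4-(benzyloxy)-3,5-dimethoxybenzaldehyde
Product: 7 [4-(benzyloxy)-3,5-dimethoxyphenyl][dimethyl(phenyl)silyl]methanol (racemic)
Conditions: PhMe2SiLi (from PhMe2SiCl, Li, THF, 0 °C), THF, −78 °C; AcOH, −78 °C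
Reagents that add atoms: dimethylphenylsilyllithium, [Li][Si](C)(C)c1ccccc1
Why: the same silyllithium 1,2-addition to an aryl aldehyde as in step 1, with the aryl ethers inert at −78 °C and cold protonation forestalling Brook rearrangement.

Step 6
Reactants: 7 [4-(benzyloxy)-3,5-dimethoxyphenyl][dimethyl(phenyl)silyl]methanol
Product: 8 {[4-(benzyloxy)-3,5-dimethoxyphenyl]chloromethyl}dimethyl(phenyl)silane (racemic)
Conditions: SOCl2, pyridine, CH2Cl2, 0 °C
Reagents that add atoms: thionyl chloride, O=S(Cl)Cl
Why: chlorodehydroxylation of the benzylic alcohol as in step 2, with the benzyl ether stable to the buffered conditions; the chloride is used without storage.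

Step 7
Reactants: 4 S-{(3,4-dimethoxyphenyl)[dimethyl(phenyl)silyl]methyl} thioacetate; 8 {[4-(benzyloxy)-3,5-dimethoxyphenyl]chloromethyl}dimethyl(phenyl)silane
Product: 10 [4-(benzyloxy)-3,5-dimethoxyphenyl][dimethyl(phenyl)silyl]methyl (3,4-dimethoxyphenyl)[dimethyl(phenyl)silyl]methyl sulfide (mixture of diastereomers), via α-silyl thiol 9 (not isolated)
Conditions: pyrrolidine (1.0 equiv), degassed DMF, 0 °C; then Cs2CO3, 8, 0 °C → rt
Reagents that add atoms: none
Why: aminolysis of the thioacetate frees thiol 9, which under carbonate displaces the benzylic chloride of 8 (thioether synthesis by substitution), so that each silyl group sits unambiguously on its own benzylic carbon; the stereocentres are inconsequential.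

Step 8
Reactants: 10 the bis(α-silylbenzyl) sulfide
Product: 11 [4-(benzyloxy)-3,5-dimethoxyphenyl][dimethyl(phenyl)silyl]methyl (3,4-dimethoxyphenyl)[dimethyl(phenyl)silyl]methyl sulfoxide (stereoisomer mixture, all leading to the same ylide)
Conditions: mCPBA (1.0 equiv), CH2Cl2, −78 °C; cold aq. NaHCO3 wash; solution kept below −20 °C and used at once
Reagents that add atoms: 3-chloroperoxybenzoic acid, OOC(=O)c1cccc(Cl)c1
Why: chemoselective sulfide-to-sulfoxide oxidation by one equivalent of peracid at low temperature, with the acid washed out cold because α-silyl sulfoxides are thermally labile.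

Step 9
Reactants: 12 fumaryl chloride; 13 (2R)-bornane-10,2-sultam (2 equiv)
Product: 14 N,N'-fumaroylbis[(2R)-bornane-10,2-sultam] ((E)-alkene)
Conditions: NaH, toluene, 0 °C → rt
Reagents that add atoms: none
Why: N-acylation of the sultam sodium salt by the diacid chloride, a standard preparation of N-enoyl sultams that retains the (E)-geometry.

Step 10
Reactants: 11 the bis(α-silylbenzyl) sulfoxide; 14 N,N'-fumaroylbis[(2R)-bornane-10,2-sultam] (2 equiv)
Product: 16 N,N'-{[(3R,4R)-2-(3,4-dimethoxyphenyl)-5-(4-benzyloxy-3,5-dimethoxyphenyl)thiolane-3,4-diyl]dicarbonyl}bis[(2R)-bornane-10,2-sultam] (C2 and C5 epimers unassigned), via thiocarbonyl ylide 15 (not isolated)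
Conditions: 14 in ClCH2CH2Cl, 70 °C; cold solution of 11 added slowly
Reagents that add atoms: none
Why: Warming the bis(α-silyl) sulfoxide starts a sila-Pummerer sequence in which one silyl group shifts from carbon to the sulfinyl oxygen, silanolate departs and strips the second silyl group, releasing the 1,3-diaryl thiocarbonyl ylide 15 and the disiloxane. The closest known reaction type is the [3+2] cycloaddition of sila-Pummerer-generated thiocarbonyl ylides with fumaric and other α,β-unsaturated acyl derivatives, N-enoyl sultams included, so only the substitution pattern is new. The thiolane ring is closed by a concerted suprafacial [π4s+π2s] union of the electron-rich C–S–C dipole with the electron-poor C=C, so both ring C–C bonds (C2–C3 and C4–C5) form in one event. C3 and C4 are trans because the (E)-geometry of the fumaroyl unit is transferred stereospecifically, and their absolute configuration is set by the two (2R)-sultams, which in the s-cis, C=O/SO2-anti conformation expose the Cα-re face of each enoyl half, that is the same (re,re) face of the C2-symmetric alkene, leading to (3R,4R). C2 and C5 follow the ylide geometry and are left uncontrolled, since both become CH2 in step 11. The step needs only π-facial selectivity (the symmetric dipolarophile raises no regiochemical question) and a cycloaddition faster than ylide closure to the thiirane, which the excess of the doubly activated dipolarophile and the slow addition of 11 are meant to secure.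

Step 11
Reactants: 16 the thiolane bis-sultam
Product: 18 N,N'-[(2R,3R)-2-(3,4-dimethoxybenzyl)-3-(4-hydroxy-3,5-dimethoxybenzyl)succinoyl]bis[(2R)-bornane-10,2-sultam], via desulfurised benzyl ether 17 (not isolated)
Conditions: Raney Ni (W-2, washed neutral), THF/EtOH, 40 °C; filtration; H2 (1 atm), Pd/C, rt; crystallisation of the major diastereomer
Reagents that add atoms: none
Why: Raney Ni hydrogenolysis of the two benzylic C–S bonds (reductive desulfurisation) turns C2 and C5 into CH2 and merges all epimers, Pd/C hydrogenolysis completes removal of the aryl benzyl ether, and the neutral conditions leave C8 and C8' untouched while only the two facial diastereomers remain to be separated.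

Step 12
Reactants: 18 the phenolic succinoyl bis-sultam
Product: 19 (2R,3R)-2-(3,4-dimethoxybenzyl)-3-(4-hydroxy-3,5-dimethoxybenzyl)butane-1,4-diol
Conditions: LiAlH4, THF, 0 °C → rt; aq. NaOH work-up
Reagents that add atoms: none
Why: hydride reduction of N-acyl sultams to primary alcohols is a standard auxiliary removal that does not epimerise the α-centres, the phenol riding through as its phenoxide and the sultam being recovered.

Step 13
Reactants: 19 the triol
Product: 20 (2R,3R)-2-(3,4-dimethoxybenzyl)-3-(4-acetoxy-3,5-dimethoxybenzyl)butane-1,4-diyl diacetate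
Conditions: Ac2O, pyridine, DMAP (cat.), CH2Cl2, rt
Reagents that add atoms: acetic anhydride, CC(=O)OC(C)=O
Why: exhaustive DMAP-catalysed O-acetylation of the two primary alcohols and the phenol, which avoids any need for selective acylation.

Step 14
Reactants: 20 the triacetate
Product: 21 Justin C, (2R,3R)-2-(3,4-dimethoxybenzyl)-3-(4-hydroxy-3,5-dimethoxybenzyl)butane-1,4-diyl diacetate
Conditions: pyrrolidine (1.2 equiv), THF, 0 °C → rt
Reagents that add atoms: none
Why: chemoselective aminolysis of the aryl acetate, whose phenoxide leaving group makes it far more reactive towards amines than the primary alkyl acetates, should free only the phenol.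

**Compound list**

1 | 3,4-dimethoxybenzaldehyde | COc1ccc(C=O)cc1OC | starting material
2 | (3,4-dimethoxyphenyl)[dimethyl(phenyl)silyl]methanol (racemic) | COc1ccc(C(O)[Si](C)(C)c2ccccc2)cc1OC | intermediate
3 | [chloro(3,4-dimethoxyphenyl)methyl]dimethyl(phenyl)silane (racemic) | COc1ccc(C(Cl)[Si](C)(C)c2ccccc2)cc1OC | intermediate
4 | S-{(3,4-dimethoxyphenyl)[dimethyl(phenyl)silyl]methyl} thioacetate (racemic) | COc1ccc(C(SC(C)=O)[Si](C)(C)c2ccccc2)cc1OC | intermediate
5 | syringaldehyde | COc1cc(C=O)cc(OC)c1O | starting material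
6 | 4-(benzyloxy)-3,5-dimethoxybenzaldehyde | COc1cc(C=O)cc(OC)c1OCc1ccccc1 | intermediate
7 | [4-(benzyloxy)-3,5-dimethoxyphenyl][dimethyl(phenyl)silyl]methanol (racemic) | COc1cc(C(O)[Si](C)(C)c2ccccc2)cc(OC)c1OCc1ccccc1 | intermediate
8 | {[4-(benzyloxy)-3,5-dimethoxyphenyl]chloromethyl}dimethyl(phenyl)silane (racemic) | COc1cc(C(Cl)[Si](C)(C)c2ccccc2)cc(OC)c1OCc1ccccc1 | intermediate
9 | (3,4-dimethoxyphenyl)[dimethyl(phenyl)silyl]methanethiol (racemic, not isolated) | COc1ccc(C(S)[Si](C)(C)c2ccccc2)cc1OC | intermediate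
10 | [4-(benzyloxy)-3,5-dimethoxyphenyl][dimethyl(phenyl)silyl]methyl (3,4-dimethoxyphenyl)[dimethyl(phenyl)silyl]methyl sulfide (diastereomer mixture) | COc1ccc(C([Si](C)(C)c2ccccc2)SC([Si](C)(C)c2ccccc2)c2cc(OC)c(OCc3ccccc3)c(OC)c2)cc1OC | intermediate
11 | the corresponding sulfoxide (stereoisomer mixture) | COc1ccc(C([Si](C)(C)c2ccccc2)S(=O)C([Si](C)(C)c2ccccc2)c2cc(OC)c(OCc3ccccc3)c(OC)c2)cc1OC | intermediate
12 | fumaryl chloride | O=C(Cl)/C=C/C(=O)Cl | starting material
13 | (2R)-bornane-10,2-sultam [(1S)-(−)-2,10-camphorsultam] | CC1(C)[C@@H]2CC[C@]13CS(=O)(=O)N[C@@H]3C2 | starting material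
14 | N,N'-fumaroylbis[(2R)-bornane-10,2-sultam] | CC1(C)[C@@H]2CC[C@]13CS(=O)(=O)N(C(=O)/C=C/C(=O)N4[C@@H]5C[C@H]6CC[C@]5(CS4(=O)=O)C6(C)C)[C@@H]3C2 | intermediate
15 | 1-(4-benzyloxy-3,5-dimethoxyphenyl)-3-(3,4-dimethoxyphenyl)thiocarbonyl ylide (not isolated) | COc1ccc(C=[S+][CH-]c2cc(OC)c(OCc3ccccc3)c(OC)c2)cc1OC | intermediate
16 | (3R,4R)-2-(3,4-dimethoxyphenyl)-5-(4-benzyloxy-3,5-dimethoxyphenyl)thiolane-3,4-dicarbonyl bis[(2R)-bornane-10,2-sultam] (C2/C5 epimers unassigned) | COc1ccc(C2[C@@H](C(=O)N5[C@@H]6C[C@H]7CC[C@]6(CS5(=O)=O)C7(C)C)[C@H](C(=O)N5[C@@H]6C[C@H]7CC[C@]6(CS5(=O)=O)C7(C)C)C(S2)c3cc(OC)c(OCc4ccccc4)c(OC)c3)cc1OC | intermediate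
17 | N,N'-[(2R,3R)-2-(3,4-dimethoxybenzyl)-3-(4-benzyloxy-3,5-dimethoxybenzyl)succinoyl]bis[(2R)-bornane-10,2-sultam] (not isolated) | COc1ccc(C[C@@H](C(=O)N5[C@@H]6C[C@H]7CC[C@]6(CS5(=O)=O)C7(C)C)[C@H](C(=O)N5[C@@H]6C[C@H]7CC[C@]6(CS5(=O)=O)C7(C)C)Cc3cc(OC)c(OCc4ccccc4)c(OC)c3)cc1OC | intermediate
18 | N,N'-[(2R,3R)-2-(3,4-dimethoxybenzyl)-3-(4-hydroxy-3,5-dimethoxybenzyl)succinoyl]bis[(2R)-bornane-10,2-sultam] | COc1ccc(C[C@@H](C(=O)N5[C@@H]6C[C@H]7CC[C@]6(CS5(=O)=O)C7(C)C)[C@H](C(=O)N5[C@@H]6C[C@H]7CC[C@]6(CS5(=O)=O)C7(C)C)Cc3cc(OC)c(O)c(OC)c3)cc1OC | intermediate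
19 | (2R,3R)-2-(3,4-dimethoxybenzyl)-3-(4-hydroxy-3,5-dimethoxybenzyl)butane-1,4-diol | COc1ccc(C[C@@H](CO)[C@H](CO)Cc2cc(OC)c(O)c(OC)c2)cc1OC | intermediate
20 | (2R,3R)-2-(3,4-dimethoxybenzyl)-3-(4-acetoxy-3,5-dimethoxybenzyl)butane-1,4-diyl diacetate | COc1ccc(C[C@@H](COC(C)=O)[C@H](COC(C)=O)Cc2cc(OC)c(OC(C)=O)c(OC)c2)cc1OC | intermediate
21 | Justin C | COc1ccc(C[C@@H](COC(C)=O)[C@H](COC(C)=O)Cc2cc(OC)c(O)c(OC)c2)cc1OC | target

**Step count**

Total: 14 steps. Longest linear sequence: 10 steps (steps 4, 5, 6, 7, 8, 10, 11, 12, 13, 14 from syringaldehyde; equally long from 3,4-dimethoxybenzaldehyde).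

**Steps most likely to fail**

Step 10. The hindered 1,3-diaryl ylide may close to the thiirane (and lose sulfur to the stilbene) or be protonated faster than it adds to the bulky bis-imide. The π-facial discrimination may also be too low to leave a separable excess of the (3R,4R) series. The fallback sets out from 1 and 6 and comes back at 19; it gives up the sulfur template for a tandem conjugate addition–alkylation on a chiral butenolide. Aldehyde 1 is converted with PhSH and BF3·OEt2 in CH2Cl2 into 3,4-dimethoxybenzaldehyde bis(phenylthio)acetal F1. Aldehyde 6 is reduced with NaBH4 in MeOH to [4-(benzyloxy)-3,5-dimethoxyphenyl]methanol F2, which PBr3 in Et2O at 0 °C turns into 2-(benzyloxy)-5-(bromomethyl)-1,3-dimethoxybenzene F3. Lithiated F1 (n-BuLi, THF, −78 °C) should add 1,4 to commercial (5R)-5-[(1R,2S,5R)-menthyloxy]furan-2(5H)-one (O=C1C=C[C@H](O[C@@H]2C[C@H](C)CC[C@H]2C(C)C)O1) anti to the menthyloxy group. The lactone enolate is then alkylated with F3 anti to the new C4 substituent, giving (3R,4R,5R)-3-[4-(benzyloxy)-3,5-dimethoxybenzyl]-4-[(3,4-dimethoxyphenyl)bis(phenylthio)methyl]-5-[(1R,2S,5R)-menthyloxy]dihydrofuran-2(3H)-one F4. Raney Ni, followed by H2 over Pd/C if needed, removes both phenylthio groups and the benzyl ether to give (3R,4R,5R)-4-(3,4-dimethoxybenzyl)-3-(4-hydroxy-3,5-dimethoxybenzyl)-5-[(1R,2S,5R)-menthyloxy]dihydrofuran-2(3H)-one F5. LiAlH4 reduces the lactone carbonyl and the acetal carbon to the two CH2OH groups with release of menthol and delivers triol 19.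

Step 7. The substitution joins two hindered secondary benzylic carbons; if it is slow, chloride 8 would be lost by solvolysis and thiol 9 by disulfide formation. The fallback sets out from 4 and 7 and comes back at 10; it makes the C–S bond through the benzylic cation instead. Thiol 9, freed from 4 with pyrrolidine as before, is condensed with alcohol 7 under ZnI2 in ClCH2CH2Cl (Lewis-acid-mediated dehydrative thioetherification of a benzylic alcohol). This by-passes chloride 8 and gives sulfide 10; no new compound arises (F0).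

Step 8. The bis(α-silylbenzyl) sulfoxide may fragment by the sila-Pummerer path already during oxidation or work-up, so that the ylide is released with 3-chlorobenzoic acid present and no dipolarophile, and is lost by protonation; over-oxidation to the sulfone is a second hazard. The fallback sets out from 4 and 6 and comes back at 16; it avoids the sulfoxide and makes the same ylide 15 by fluoride-induced 1,3-elimination. Thiol 9, freed from 4 with pyrrolidine, is condensed with aldehyde 6 under anhydrous HCl (CH2Cl2, MgSO4, −20 °C) to give [4-(benzyloxy)-3,5-dimethoxyphenyl]chloromethyl (3,4-dimethoxyphenyl)[dimethyl(phenyl)silyl]methyl sulfide F6, used crude. CsF in MeCN in the presence of 14 removes the silyl group with loss of chloride, and the ylide is trapped as 16.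

**Further compounds**

F1 | step 10 | 3,4-dimethoxybenzaldehyde bis(phenylthio)acetal | COc1ccc(C(Sc2ccccc2)Sc2ccccc2)cc1OC
F2 | step 10 | [4-(benzyloxy)-3,5-dimethoxyphenyl]methanol | COc1cc(CO)cc(OC)c1OCc1ccccc1
F3 | step 10 | 2-(benzyloxy)-5-(bromomethyl)-1,3-dimethoxybenzene | COc1cc(CBr)cc(OC)c1OCc1ccccc1
F4 | step 10 | (3R,4R,5R)-3-[4-(benzyloxy)-3,5-dimethoxybenzyl]-4-[(3,4-dimethoxyphenyl)bis(phenylthio)methyl]-5-[(1R,2S,5R)-menthyloxy]dihydrofuran-2(3H)-one | O=C1O[C@@H](O[C@@H]2C[C@H](C)CC[C@H]2C(C)C)[C@H](C(Sc2ccccc2)(Sc2ccccc2)c2ccc(OC)c(OC)c2)[C@H]1Cc1cc(OC)c(OCc2ccccc2)c(OC)c1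
F5 | step 10 | (3R,4R,5R)-4-(3,4-dimethoxybenzyl)-3-(4-hydroxy-3,5-dimethoxybenzyl)-5-[(1R,2S,5R)-menthyloxy]dihydrofuran-2(3H)-one | O=C1O[C@@H](O[C@@H]2C[C@H](C)CC[C@H]2C(C)C)[C@H](Cc2ccc(OC)c(OC)c2)[C@H]1Cc1cc(OC)c(O)c(OC)c1
F0 | step 7 | none | none
F6 | step 8 | [4-(benzyloxy)-3,5-dimethoxyphenyl]chloromethyl (3,4-dimethoxyphenyl)[dimethyl(phenyl)silyl]methyl sulfide | COc1ccc(C([Si](C)(C)c2ccccc2)SC(Cl)c2cc(OC)c(OCc3ccccc3)c(OC)c2)cc1OC
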